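**Strategy**

The quinone ring (C1 and C4 carbonyls, C2 hydroxyl, C3 henicosyl, C5 methoxy) is cut at C2–C3 and C4–C5. The para-related oxygenated carbons C2 and C5, with C1 and C6 between them, are recognised as a ring-opened 2-methoxyfuran whose ring oxygen is the C2 hydroxyl oxygen. C3 and C4 are the carbons of tetracos-2-ynal, whose formyl group activates the alkyne and marks C4 for oxygenation. One Diels–Alder cycloaddition with ring-opening aromatisation forms both bonds and sets the whole substitution pattern. Dakin oxidation (CHO to OH) and Teuber oxidation at C1 then give the hydroxyquinone.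

Key step: step 2

Remark: the target has no stereocentre; cycloadduct 7 forms as a racemate whose two bridgehead centres are lost on aromatisation, and in step 2 all atoms of 5 and 6 end up in 8.

**Route**

Step 1
Reactants: 1 1-bromoicosane, 2 propyne
Product: 5 tetracos-2-ynal, via 1,3-dilithiopropyne 3 (not isolated), via lithium tricos-1-yn-1-ide 4 (not isolated)
Conditions: 2, n-BuLi (2 equiv), TMEDA, Et2O/hexane, −78 °C to 0 °C; then 1, THF, −78 °C to rt; then DMF, −20 °C to rt; inverse quench into cold aq. HCl
Reagents that add atoms: N,N-dimethylformamide, CN(C)C=O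
Why: Double deprotonation of propyne gives the propargylic/acetylenic dianion, which the primary bromide should alkylate at the more nucleophilic sp3 carbon (SN2 propargylation), and the remaining lithium acetylide is then formylated by DMF (Bouveault-type formylation), the acidic inverse quench keeping the liberated amine from adding to the ynal.

Step 2
Reactants: 5 tetracos-2-ynal, 6 2-methoxyfuran
Product: 8 2-henicosyl-3-hydroxy-6-methoxybenzaldehyde, via oxanorbornadiene cycloadduct 7 (not isolated)
Conditions: 6 (3 equiv), toluene, 80 °C, sealed tube, N2
Reagents that add atoms: none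
Why: Normal-electron-demand Diels–Alder reaction: the electron-rich furan diene (C2 to C5) adds across the formyl-activated triple bond of 5 in an asynchronous [4+2] cycloaddition, furan C5 (largest HOMO coefficient) bonding to the henicosyl-bearing β-carbon and the methoxy-bearing furan C2 to the formyl-bearing α-carbon. The ketal-type bridge C–O bond of cycloadduct 7 should then ionise to a methoxy-stabilised oxocarbenium ion, and loss of the other bridgehead proton aromatises the ring, so that the furan oxygen becomes the phenolic hydroxyl. The closest known reaction type is the cycloaddition/ring-opening aromatisation of 2-alkoxyfurans with acetylenic esters and ketones to 4-alkoxyphenols. The six-membered carbocycle is closed by the intermolecular [4+2] cycloaddition itself, both ring bonds forming in the same event, and the oxygen bridge is only temporary. No stereocentre survives, since the two bridgehead centres of racemic 7 are erased on aromatisation. The step needs head-to-head regioselectivity, which the C2 donor of the furan and the polarisation of the ynal secure, and ring closure in preference to open-chain conjugate substitution or 1,2-addition to the aldehyde, which acid-free thermal conditions in a non-polar solvent should favour.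

Step 3
Reactants: 8 2-henicosyl-3-hydroxy-6-methoxybenzaldehyde
Product: 10 2-henicosyl-4-methoxybenzene-1,3-diol, via aryl formate 9 (not isolated)
Conditions: mCPBA, CH2Cl2, 0 °C to rt; then MeOH, cat. HCl, rt, under argon
Reagents that add atoms: mCPBA (3-chloroperoxybenzoic acid), OOC(=O)c1cccc(Cl)c1
Why: Dakin-type Baeyer–Villiger oxidation, in which the electron-rich ortho-methoxy aryl group should migrate in the Criegee intermediate to give the aryl formate, whose acid-catalysed methanolysis frees the second phenol.

Step 4
Reactants: 10 2-henicosyl-4-methoxybenzene-1,3-diol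
Product: 11 3-henicosyl-2-hydroxy-5-methoxycyclohexa-2,5-diene-1,4-dione
Conditions: (KSO3)2NO (2.2 equiv), KH2PO4, THF/H2O, 0 °C to rt
Reagents that add atoms: potassium nitrosodisulfonate, [K+].[K+].[O]N(S(=O)(=O)[O-])S(=O)(=O)[O-]
Why: Teuber oxidation, in which the nitroxide should oxygenate the only unsubstituted ring carbon that is para to one hydroxyl and ortho to the other, giving the para-quinone with the remaining hydroxyl kept as the enolic 2-hydroxy group (the ortho-quinone alternative is a tautomer of the same product).

**Compound list**

1 | 1-bromoicosane | CCCCCCCCCCCCCCCCCCCCBr | starting material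
2 | propyne | CC#C | starting material
3 | 1,3-dilithiopropyne | [Li]CC#C[Li] | intermediate
4 | lithium tricos-1-yn-1-ide | CCCCCCCCCCCCCCCCCCCCCC#C[Li] | intermediate
5 | tetracos-2-ynal | CCCCCCCCCCCCCCCCCCCCCC#CC=O | intermediate
6 | 2-methoxyfuran | COc1ccco1 | starting material
7 | 3-henicosyl-1-methoxy-7-oxabicyclo[2.2.1]hepta-2,5-diene-2-carbaldehyde (racemic, one enantiomer drawn) | CO[C@]12C=C[C@H](O1)C(CCCCCCCCCCCCCCCCCCCCC)=C2C=O | intermediate
8 | 2-henicosyl-3-hydroxy-6-methoxybenzaldehyde | CCCCCCCCCCCCCCCCCCCCCc1c(O)ccc(OC)c1C=O | intermediate
9 | 2-henicosyl-3-hydroxy-6-methoxyphenyl formate | CCCCCCCCCCCCCCCCCCCCCc1c(O)ccc(OC)c1OC=O | intermediate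
10 | 2-henicosyl-4-methoxybenzene-1,3-diol | CCCCCCCCCCCCCCCCCCCCCc1c(O)ccc(OC)c1O | intermediate
11 | 3-henicosyl-2-hydroxy-5-methoxycyclohexa-2,5-diene-1,4-dione | CCCCCCCCCCCCCCCCCCCCCC1=C(O)C(=O)C=C(OC)C1=O | target

**Step count and risks**

Total step count: 4. Longest linear sequence: 4 steps (1 → 5 → 8 → 10 → 11).

Steps most likely to fail:

1. Step 2. After the first C–C bond forms, the zwitterion may transfer a proton instead of closing the ring (net conjugate substitution at the furan), the furan may add 1,2 to the aldehyde, or the furan may be lost by ring opening before it reacts. The fallback sets out from 1 and returns at 10, building the arene by directed ortho-metalation instead of cycloaddition. Purchased 4-methoxybenzene-1,3-diol (COc1ccc(O)cc1O) would be protected (MOMCl, i-Pr2NEt, CH2Cl2) as 1-methoxy-2,4-bis(methoxymethoxy)benzene F1. n-BuLi (THF, 0 °C) should remove the proton flanked by the two acetal oxygens to give [3-methoxy-2,6-bis(methoxymethoxy)phenyl]lithium F2, which DMF (aq. NH4Cl work-up) converts into 3-methoxy-2,6-bis(methoxymethoxy)benzaldehyde F3. Bromide 1 and Mg (THF) give icosylmagnesium bromide F4, which adds to F3 (aq. NH4Cl work-up) to give racemic 1-[3-methoxy-2,6-bis(methoxymethoxy)phenyl]henicosan-1-ol F5. Hydrogenolysis of the benzylic C–O bond with concurrent acetal cleavage (H2, Pd/C, HCl, MeOH) should then give 10.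

2. Step 1. The second deprotonation of propyne may stay incomplete, so that alkylation is slow and elimination of the bromide competes, or liberated amine may add to the ynal during the quench. The fallback sets out from 1 and returns at 5 through isolable intermediates. 1-(Trimethylsilyl)propyne would be lithiated (n-BuLi, THF, −20 °C) to [3-(trimethylsilyl)prop-2-yn-1-yl]lithium F6, which 1 alkylates to trimethyl(tricos-1-yn-1-yl)silane F7. K2CO3 in MeOH/THF removes the silyl group to give tricos-1-yne F8, and n-BuLi followed by DMF converts F8 through acetylide 4 into 5.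

3. Step 4. The nitroxide may attack the methoxy-bearing carbon with loss of methanol, or the electron-rich ring may be over-oxidised. The fallback sets out from 10 and returns at 11, bringing in the last oxygen by C-formylation and Dakin oxidation. Vilsmeier–Haack formylation (POCl3, DMF, then water) at the only free position activated by both hydroxyls should give 3-henicosyl-2,4-dihydroxy-5-methoxybenzaldehyde F9. Alkaline H2O2 (Dakin oxidation) would give 3-henicosyl-5-methoxybenzene-1,2,4-triol F10, which air (O2, aq. NaHCO3/THF) should oxidise to 11.

**Further compounds**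

F1 | step 2 | 1-methoxy-2,4-bis(methoxymethoxy)benzene | COCOc1ccc(OC)c(OCOC)c1
F2 | step 2 | [3-methoxy-2,6-bis(methoxymethoxy)phenyl]lithium | [Li]c1c(OCOC)ccc(OC)c1OCOC
F3 | step 2 | 3-methoxy-2,6-bis(methoxymethoxy)benzaldehyde | O=Cc1c(OCOC)ccc(OC)c1OCOC
F4 | step 2 | icosylmagnesium bromide | CCCCCCCCCCCCCCCCCCCC[Mg]Br
F5 | step 2 | 1-[3-methoxy-2,6-bis(methoxymethoxy)phenyl]henicosan-1-ol (racemic) | CCCCCCCCCCCCCCCCCCCCC(O)c1c(OCOC)ccc(OC)c1OCOC
F6 | step 1 | [3-(trimethylsilyl)prop-2-yn-1-yl]lithium | [Li]CC#C[Si](C)(C)C
F7 | step 1 | trimethyl(tricos-1-yn-1-yl)silane | CCCCCCCCCCCCCCCCCCCCCC#C[Si](C)(C)C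
F8 | step 1 | tricos-1-yne | CCCCCCCCCCCCCCCCCCCCCC#C
F9 | step 4 | 3-henicosyl-2,4-dihydroxy-5-methoxybenzaldehyde | CCCCCCCCCCCCCCCCCCCCCc1c(O)c(C=O)cc(OC)c1O
F10 | step 4 | 3-henicosyl-5-methoxybenzene-1,2,4-triol | CCCCCCCCCCCCCCCCCCCCCc1c(O)c(O)cc(OC)c1O
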